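All constants were set for the occasion.

You want the ring, so ask how much of the substrate ends there in this flask.

    substrate + activated form → open dimer (k1 = 6.0 × 10⁻⁴ M⁻¹ s⁻¹)
    activated form ⇌ ring (K2 = 0.87, k2 = 7.5 × 10⁻⁴ s⁻¹)
    substrate + activator → activated form (k3 = 0.010 M⁻¹ s⁻¹)

substrate 0.050 M; activator 0.0550 M; time 2.5 d

* why nothing more happens at 2.5 d, or that something still does (it is still moving / the activator has run out first / all of the substrate has reacted / forward and back rates have come level)
* amount of ring at 2.5 d, in percent of the substrate charged

- percent here means substrate units held: one open dimer counts as two
- the reaction counts as stopped when no species that holds the substrate changes by six tenths of a point or more over the second half of the time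
- run time (flask): 2.5 d

1. Here is the oddity. By its forward rate alone, activated form has a half-life of 0.26 h on the way to ring, and the run lasts 234 such half-lives. Yet the equilibrium constant is 0.87, so you expect less ring than activated form.

2. The way back clears this up. Ring reopens with a rate constant of 8.62 × 10⁻⁴ s⁻¹, larger than the 7.5 × 10⁻⁴ s⁻¹ with which it forms, so the forward and back rates come level while [ring] stands below [activated form]. A constant of 1 is the zero of the scale, an even split. Here the split is 46.5%: this is the ring share, ring over ring plus activated form at balance.

3. In this flask, activator at 0.0550 M exceeds substrate at 0.050 M, so substrate is the limiting reagent. The excess gives a pseudo-first-order tail with a lifetime of 5.56 h, well inside the run. I therefore expect all of the substrate to react.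

4. With spent activator as the clock, and [activated form] as the unclosed part of the pool, my rough integral sends 10.5% of the substrate to open dimer. The ring share of the remainder gives 41.6%.

5. The forecast says all of the substrate has reacted and gives 42.5%, above my figure. Its grounds include this: “The slow dimer step only gets to act while free substrate remains”.

The simulation of this flask gives 42.5% of ring and the end the forecast named: all of the substrate has reacted. Open dimer holds 8.69%, less than my 10.5%, and the ring share taken of the remainder gives 42.5% of the substrate. The forecast's end no longer holds in a second flask, charged with 0.12 M of substrate, where activator falls to 0% with 14.5% of the substrate left and open dimer at 79.4%. There, ring at 2.87% beside activated form at 3.28% reads as a share of 46.7%.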